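**Retrosynthetic overview**

1. Numbering used: ring A = C1, C2, C3, C4, C5, C10 (C4 quaternary, carrying CH3 and the side chain C1'–C12'; C5=C10 is the ring-fusion alkene); ring B = C5–C10 (C8 = CHMe, C9 = C(Me)CH2Ar).
2. Late stage: the bis-sulfate comes from the hydroquinone, which comes from its dimethyl ether, with the diol masked as a cyclic carbonate. The side chain is joined at C2'–C3' by B-alkyl Suzuki–Miyaura coupling of the C4-vinyl core 13 with the (E)-vinyl iodide 24, which is made from geraniol.
3. Ring A is disconnected by a Diels–Alder reaction: diene C5=C10–C1=C2 (a 1-vinylcyclohexene built on ring B) plus methacrolein (C3=C4, the C4 methyl, C1' as CHO). The CHO then becomes vinyl, and the C1=C10 bond is shifted by acid to C5=C10.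
4. Enabling feature: ring A holds one stereocentre only, the quaternary C4, which lies between CH2-3 and the sp2 carbon C5. C4(CH3)(CH2R) is the retron of an α-methylacrolein dienophile, and because C5 ends trigonal, the C4 configuration depends only on the dienophile face (catalyst control), not on endo/exo mode or diene face.
5. Ring order: arene (bought), then ring B (bought as 2-methylcyclohexenone; C8 and C9 set by conjugate methylation and enolate benzylation), then ring A last, in step 5.

Key step: step 5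

Assumption 1: the absolute sense of the two catalyst-controlled steps (1 and 5) is fixed by the choice of ligand or catalyst antipode; the ligand is to be used as whichever antipode delivers 3S in step 1, and the catalyst antipode named is the one expected to give attack on the Re face at C2 of methacrolein in step 5.
Assumption 2: the target is drawn as the free bis(hydrogen sulfate); it is reached from its disodium salt by proton exchange in the last step.

**Route**

Step 1
Reactants: 1 2-methylcyclohex-2-en-1-one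
Product: 3 (3S)-2,3-dimethylcyclohex-1-en-1-yl acetate, via dimethylaluminium enolate 2 (not isolated)
Conditions: Me3Al (1.3 equiv), Cu(O2C-C4H3S) (copper thiophene-2-carboxylate, 2 mol %), binaphthol-derived phosphoramidite with a bis(1-phenylethyl)amino group (4 mol %, axis and both stereocentres of like configuration, in the antipode that leads to the 3S product), Et2O, −30 °C; then Ac2O, −30 °C → rt
Reagents that add atoms: trimethylaluminium, C[Al](C)C; acetic anhydride, CC(=O)OC(C)=O
Why: Copper-catalysed asymmetric conjugate addition of methyl to the trisubstituted enone, in which the chiral phosphoramidite complex of monovalent copper selects the enone face and sets C8, followed by O-acylation of the aluminium enolate, which fixes the enolate regiochemistry.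

Step 2
Reactants: 3 (3S)-2,3-dimethylcyclohex-1-en-1-yl acetate; 4 2,5-dimethoxybenzyl bromide
Product: 6 (2R,3S)-2-[(2,5-dimethoxyphenyl)methyl]-2,3-dimethylcyclohexan-1-one, via lithium enolate 5 (not isolated)
Conditions: MeLi (2.05 equiv), THF, 0 °C; then 4, DMPU, −40 °C → rt
Reagents that add atoms: none
Why: Cleavage of the enol acetate by MeLi gives the tetrasubstituted lithium enolate regiospecifically, and its C-alkylation by the benzylic bromide should take place on the face opposite the neighbouring C8 methyl, setting the quaternary C9 with the two methyls cis (enolate alkylation).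

Step 3
Reactants: 6 (2R,3S)-2-[(2,5-dimethoxyphenyl)methyl]-2,3-dimethylcyclohexan-1-one
Product: 8 (5S,6R)-6-[(2,5-dimethoxyphenyl)methyl]-5,6-dimethylcyclohex-1-en-1-yl trifluoromethanesulfonate, via potassium enolate 7 (not isolated)
Conditions: KN(SiMe3)2, THF, −78 °C; PhNTf2, −78 → 0 °C
Reagents that add atoms: N-phenylbis(trifluoromethanesulfonimide), O=S(=O)(N(c1ccccc1)S(=O)(=O)C(F)(F)F)C(F)(F)F
Why: Enolisation can occur only towards C5 because C9 is quaternary, so O-triflation of the potassium enolate gives a single enol triflate without touching a stereocentre.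

Step 4
Reactants: 8 (5S,6R)-6-[(2,5-dimethoxyphenyl)methyl]-5,6-dimethylcyclohex-1-en-1-yl trifluoromethanesulfonate
Product: 9 2-{[(1R,6S)-2-ethenyl-1,6-dimethylcyclohex-2-en-1-yl]methyl}-1,4-dimethoxybenzene
Conditions: CH2=CHSnBu3, Pd(PPh3)4 (5 mol %), LiCl, THF, 65 °C
Reagents that add atoms: tributyl(vinyl)stannane, C=C[Sn](CCCC)(CCCC)CCCC
Why: Stille coupling under zerovalent palladium catalysis with LiCl is a standard way to turn a hindered enol triflate into a 1,3-diene with the ring double bond kept in place.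

Step 5
Reactants: 9 2-{[(1R,6S)-2-ethenyl-1,6-dimethylcyclohex-2-en-1-yl]methyl}-1,4-dimethoxybenzene; 10 methacrolein
Product: 11 (1S,5R,6S)-5-[(2,5-dimethoxyphenyl)methyl]-1,5,6-trimethyl-1,2,3,5,6,7,8,8a-octahydronaphthalene-1-carbaldehyde (CHO and CH3 on C4, C1=C10, H on C5; both epimers at C5 are carried on)
Conditions: 10 (3 equiv), (S)-3,3-diphenyl-1-(2-methylphenyl)tetrahydro-1H,3H-pyrrolo[1,2-c][1,3,2]oxazaborole premixed with HNTf2 (20 mol %, oxazaborole in slight excess), CH2Cl2, −78 → −40 °C
Reagents that add atoms: none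
Why: This is a Lewis-acid-catalysed [4+2] cycloaddition, the closest known type being the enantioselective Diels–Alder reaction of 2-substituted acroleins with acyclic and semicyclic dienes under protonated oxazaborolidine catalysis, in which the boron cation binds the aldehyde and lowers its LUMO. Ring A is closed by a concerted, asynchronous suprafacial–suprafacial cycloaddition in which the C2–C3 bond between the two unhindered CH2 termini leads and the C4–C5 bond follows. The only new stereocentre that survives, the quaternary C4, is fixed solely by the face of methacrolein that bonds to C5 (the Re face at C2 of the aldehyde), and that face is chosen by the catalyst and not by the diene. The second new centre, C5–H, depends on endo/exo mode and diene face but becomes trigonal in step 7, so both C5 epimers are productive. The step needs regioselectivity (C4 to C5) and catalyst control of the dienophile face: the first should follow from the directing effect of the ring substituent on the diene terminus C5 under Lewis acid catalysis and from the s-cis preference that the quaternary C9 imposes on the vinyl group. One operation thus delivers ring A, the C4 methyl, and the aldehyde carbon that becomes C1' of the side chain.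

Step 6
Reactants: 11 (1S,5R,6S)-5-[(2,5-dimethoxyphenyl)methyl]-1,5,6-trimethyl-1,2,3,5,6,7,8,8a-octahydronaphthalene-1-carbaldehyde
Product: 12 (1R,5R,6S)-1-ethenyl-5-[(2,5-dimethoxyphenyl)methyl]-1,5,6-trimethyl-1,2,3,5,6,7,8,8a-octahydronaphthalene (both epimers at C5 of the core numbering)
Conditions: Ph3PCH3Br, KOtBu, THF, 0 °C → rt
Reagents that add atoms: methyltriphenylphosphonium bromide, C[P+](c1ccccc1)(c1ccccc1)c1ccccc1.[Br-]
Why: Wittig methylenation of a non-enolisable neopentyl aldehyde, in which the quaternary C4 has no α-hydrogen and cannot epimerise.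

Step 7
Reactants: 12 (1R,5R,6S)-1-ethenyl-5-[(2,5-dimethoxyphenyl)methyl]-1,5,6-trimethyl-1,2,3,5,6,7,8,8a-octahydronaphthalene
Product: 13 2-{[(1R,2S,5R)-5-ethenyl-1,2,5-trimethyl-1,2,3,4,5,6,7,8-octahydronaphthalen-1-yl]methyl}-1,4-dimethoxybenzene
Conditions: p-TsOH·H2O (10 mol %), benzene, 70 °C
Reagents that add atoms: none
Why: Acid-catalysed alkene isomerisation (protonation at C1 to the tertiary C10 cation, then loss of H-5) should move the double bond into the tetrasubstituted C5=C10 position between the two quaternary carbons, the expected thermodynamic position in this octalin, and it removes the stereocentre at C5 so that both epimers converge.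

Step 8
Reactants: 14 geraniol
Product: 15 [(2R,3R)-3-methyl-3-(4-methylpent-3-en-1-yl)oxiran-2-yl]methanol
Conditions: Ti(OiPr)4 (5 mol %), D-(−)-diethyl tartrate (7 mol %), t-BuOOH (anhydrous), 4 Å molecular sieves, CH2Cl2, −20 °C
Reagents that add atoms: tert-butyl hydroperoxide, CC(C)(C)OO
Why: Sharpless asymmetric epoxidation of the allylic alcohol, in which the D-tartrate ligand on titanium directs oxygen to the face that gives the (2R,3R)-epoxide and thereby fixes the later tertiary carbinol C8'.

Step 9
Reactants: 15 [(2R,3R)-3-methyl-3-(4-methylpent-3-en-1-yl)oxiran-2-yl]methanol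
Product: 17 (2R,3R)-3,7-dimethyl-1-(phenylsulfanyl)oct-6-ene-2,3-diol, via terminal epoxide alkoxide 16 (not isolated)
Conditions: PhSH (slow addition), NaOH (0.5 M aq), t-BuOH, 80 °C
Reagents that add atoms: thiophenol, Sc1ccccc1
Why: Payne rearrangement–opening, in which the primary alkoxide opens the oxirane at C2 with inversion (setting the later C7' carbinol) and thiolate then attacks the CH2 of the more reactive terminal epoxide while C3 keeps its oxygen.

Step 10
Reactants: 17 (2R,3R)-3,7-dimethyl-1-(phenylsulfanyl)oct-6-ene-2,3-diol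
Product: 19 (2R)-6-methyl-2-[(2S)-oxiran-2-yl]hept-5-en-2-ol, via sulfonium salt 18 (not isolated)
Conditions: Me3OBF4, CH2Cl2, 0 °C → rt; then NaOH (2 M aq), rt
Reagents that add atoms: none
Why: S-Methylation turns the sulfide into a leaving group and the neighbouring secondary alkoxide displaces it at the primary carbon (intramolecular SN2, 3-exo-tet), so both carbinol configurations are retained.

Step 11
Reactants: 19 (2R)-6-methyl-2-[(2S)-oxiran-2-yl]hept-5-en-2-ol
Product: 21 (5S,6R)-6,10-dimethylundec-9-en-1-yne-5,6-diol, via silylalkyne diol 20 (not isolated)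
Conditions: 1-(trimethylsilyl)propyne, n-BuLi, THF, −78 → −20 °C (3.5 equiv of the propargylic lithium reagent); 19, DMPU, −78 → 0 °C; then K2CO3, MeOH, rt
Reagents that add atoms: 1-(trimethylsilyl)propyne, CC#C[Si](C)(C)C
Why: The propargylic organolithium opens the terminal epoxide at its CH2 carbon (SN2, no stereocentre involved) and mild methanolysis removes the alkynyl silane.

Step 12
Reactants: 21 (5S,6R)-6,10-dimethylundec-9-en-1-yne-5,6-diol
Product: 23 (1E,5S,6R)-1-iodo-2,6,10-trimethylundeca-1,9-diene-5,6-diol, via alkenylalane 22 (not isolated)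
Conditions: Me3Al (5 equiv), Cp2ZrCl2 (0.5 equiv), CH2Cl2, 0 °C → rt; then I2, THF, −30 °C
Reagents that add atoms: trimethylaluminium, C[Al](C)C; iodine, II
Why: Zirconium-catalysed syn-carboalumination of the terminal alkyne (Negishi carboalumination, methyl to the internal carbon) followed by iodinolysis with retention should give the (E)-2-methyl-1-iodoalkene, the diol being carried as its aluminium alkoxides.

Step 13
Reactants: 23 (1E,5S,6R)-1-iodo-2,6,10-trimethylundeca-1,9-diene-5,6-diol
Product: 24 (4R,5S)-5-[(3E)-4-iodo-3-methylbut-3-en-1-yl]-4-methyl-4-(4-methylpent-3-en-1-yl)-1,3-dioxolan-2-one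
Conditions: 1,1'-carbonyldiimidazole (1.5 equiv), DMAP (cat.), toluene, 80 °C
Reagents that add atoms: 1,1'-carbonyldiimidazole, O=C(n1ccnc1)n1ccnc1
Why: Carbonylation of the 1,2-diol to the five-membered cyclic carbonate gives a mask that is later removed by base and not by acid, with both configurations unchanged.

Step 14
Reactants: 13 2-{[(1R,2S,5R)-5-ethenyl-1,2,5-trimethyl-1,2,3,4,5,6,7,8-octahydronaphthalen-1-yl]methyl}-1,4-dimethoxybenzene; 24 (4R,5S)-5-[(3E)-4-iodo-3-methylbut-3-en-1-yl]-4-methyl-4-(4-methylpent-3-en-1-yl)-1,3-dioxolan-2-one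
Product: 26 (4R,5S)-5-[(3E)-6-{(1R,5R,6S)-5-[(2,5-dimethoxyphenyl)methyl]-1,5,6-trimethyl-1,2,3,4,5,6,7,8-octahydronaphthalen-1-yl}-3-methylhex-3-en-1-yl]-4-methyl-4-(4-methylpent-3-en-1-yl)-1,3-dioxolan-2-one, via alkylborane 25 (not isolated)
Conditions: 9-BBN-H, THF, rt → 50 °C; then 24, Pd(dppf)Cl2 (5 mol %), AsPh3 (10 mol %), K3PO4 (3 equiv, aq), DMF, rt
Reagents that add atoms: none
Why: Anti-Markovnikov hydroboration of the only unhindered alkene (the vinyl group; the tetrasubstituted C5=C10 bond is inert to 9-BBN) followed by B-alkyl Suzuki–Miyaura coupling, which proceeds with retention of the (E) geometry and joins C2' to C3'.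

Step 15
Reactants: 26 (coupled dimethyl ether carbonate)
Product: 28 hydroquinone carbonate (2,5-dihydroxybenzyl analogue of 26), via quinone 27 (not isolated)
Conditions: (NH4)2Ce(NO3)6 (2.5 equiv), MeCN/H2O (3:1), 0 °C, 15 min; then Na2S2O4 (aq), EtOAc, rt
Reagents that add atoms: water, O
Why: Oxidative demethylation of the 1,4-dimethoxyarene by tetravalent cerium (single-electron oxidation with water as the oxygen source) gives the quinone, and dithionite reduces it to the hydroquinone, with the isolated alkenes and the carbonate as spectators.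

Step 16
Reactants: 28 hydroquinone carbonate
Product: 29 bis(hydrogen sulfate) carbonate
Conditions: SO3·pyridine (10 equiv), pyridine, rt → 40 °C
Reagents that add atoms: sulfur trioxide pyridine complex, O=S(=O)([O-])[n+]1ccccc1
Why: O-Sulfation of both phenols with the SO3·pyridine complex, which is selective because no aliphatic hydroxyl is free while the diol is held as the carbonate.

Step 17
Reactants: 29 bis(hydrogen sulfate) carbonate
Product: 31 CNP0442769.2, 2-{[(1R,2S,5R)-5-[(3E,7S,8R)-7,8-dihydroxy-4,8,12-trimethyltrideca-3,11-dien-1-yl]-1,2,5-trimethyl-1,2,3,4,5,6,7,8-octahydronaphthalen-1-yl]methyl}-1,4-phenylene bis(hydrogen sulfate), via disodium salt 30 (not isolated)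
Conditions: NaOH (0.5 M), MeOH/H2O, rt; then Dowex 50W (H+ form), 0 °C
Reagents that add atoms: none
Why: Hydroxide hydrolysis of the cyclic carbonate (acyl–oxygen cleavage, so both carbinol configurations are kept) under conditions to which aryl sulfate monoesters are stable, followed by exchange of sodium for protons.

**Compound list**

1 | 2-methylcyclohex-2-en-1-one | CC1=CCCCC1=O | starting material
2 | dimethylaluminium (3S)-2,3-dimethylcyclohex-1-en-1-olate | C[Al](C)OC1=C(C)[C@@H](C)CCC1 | intermediate
3 | (3S)-2,3-dimethylcyclohex-1-en-1-yl acetate | CC(=O)OC1=C(C)[C@@H](C)CCC1 | intermediate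
4 | 2,5-dimethoxybenzyl bromide | COc1ccc(OC)c(CBr)c1 | starting material
5 | lithium (3S)-2,3-dimethylcyclohex-1-en-1-olate | [Li]OC1=C(C)[C@@H](C)CCC1 | intermediate
6 | (2R,3S)-2-[(2,5-dimethoxyphenyl)methyl]-2,3-dimethylcyclohexan-1-one | O=C1CCC[C@H](C)[C@@]1(C)Cc1cc(OC)ccc1OC | intermediate
7 | potassium (5S,6R)-6-[(2,5-dimethoxyphenyl)methyl]-5,6-dimethylcyclohex-1-en-1-olate | [K]OC1=CCC[C@H](C)[C@@]1(C)Cc1cc(OC)ccc1OC | intermediate
8 | (5S,6R)-6-[(2,5-dimethoxyphenyl)methyl]-5,6-dimethylcyclohex-1-en-1-yl trifluoromethanesulfonate | FC(F)(F)S(=O)(=O)OC1=CCC[C@H](C)[C@@]1(C)Cc1cc(OC)ccc1OC | intermediate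
9 | 2-{[(1R,6S)-2-ethenyl-1,6-dimethylcyclohex-2-en-1-yl]methyl}-1,4-dimethoxybenzene | C=CC1=CCC[C@H](C)[C@@]1(C)Cc1cc(OC)ccc1OC | intermediate
10 | methacrolein | CC(=C)C=O | starting material
11 | (1S,5R,6S)-5-[(2,5-dimethoxyphenyl)methyl]-1,5,6-trimethyl-1,2,3,5,6,7,8,8a-octahydronaphthalene-1-carbaldehyde, epimers at C8a (core C5), that centre left undefined | O=C[C@@]1(C)CCC=C2C1CC[C@H](C)[C@@]2(C)Cc1cc(OC)ccc1OC | intermediate
12 | (1R,5R,6S)-1-ethenyl-5-[(2,5-dimethoxyphenyl)methyl]-1,5,6-trimethyl-1,2,3,5,6,7,8,8a-octahydronaphthalene, epimers at C8a, that centre left undefined | C=C[C@@]1(C)CCC=C2C1CC[C@H](C)[C@@]2(C)Cc1cc(OC)ccc1OC | intermediate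
13 | 2-{[(1R,2S,5R)-5-ethenyl-1,2,5-trimethyl-1,2,3,4,5,6,7,8-octahydronaphthalen-1-yl]methyl}-1,4-dimethoxybenzene | C=C[C@@]1(C)CCCC2=C1CC[C@H](C)[C@@]2(C)Cc1cc(OC)ccc1OC | intermediate
14 | geraniol | CC(C)=CCC/C(C)=C/CO | starting material
15 | [(2R,3R)-3-methyl-3-(4-methylpent-3-en-1-yl)oxiran-2-yl]methanol | CC(C)=CCC[C@@]1(C)O[C@@H]1CO | intermediate
16 | sodium (2R)-6-methyl-2-[(2S)-oxiran-2-yl]hept-5-en-2-olate | CC(C)=CCC[C@@](C)([O-])[C@@H]1CO1.[Na+] | intermediate
17 | (2R,3R)-3,7-dimethyl-1-(phenylsulfanyl)oct-6-ene-2,3-diol | CC(C)=CCC[C@@](C)(O)[C@@H](O)CSc1ccccc1 | intermediate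
18 | [(2R,3R)-2,3-dihydroxy-3,7-dimethyloct-6-en-1-yl](methyl)phenylsulfonium tetrafluoroborate | CC(C)=CCC[C@@](C)(O)[C@@H](O)C[S+](C)c1ccccc1.F[B-](F)(F)F | intermediate
19 | (2R)-6-methyl-2-[(2S)-oxiran-2-yl]hept-5-en-2-ol | CC(C)=CCC[C@@](C)(O)[C@@H]1CO1 | intermediate
20 | (5S,6R)-6,10-dimethyl-1-(trimethylsilyl)undec-9-en-1-yne-5,6-diol | CC(C)=CCC[C@@](C)(O)[C@@H](O)CCC#C[Si](C)(C)C | intermediate
21 | (5S,6R)-6,10-dimethylundec-9-en-1-yne-5,6-diol | CC(C)=CCC[C@@](C)(O)[C@@H](O)CCC#C | intermediate
22 | (E)-alkenyldimethylalane from 21, both hydroxyls as dimethylaluminium alkoxides | CC(C)=CCC[C@@](C)(O[Al](C)C)[C@@H](O[Al](C)C)CC/C(C)=C/[Al](C)C | intermediate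
23 | (1E,5S,6R)-1-iodo-2,6,10-trimethylundeca-1,9-diene-5,6-diol | CC(C)=CCC[C@@](C)(O)[C@@H](O)CC/C(C)=C/I | intermediate
24 | (4R,5S)-5-[(3E)-4-iodo-3-methylbut-3-en-1-yl]-4-methyl-4-(4-methylpent-3-en-1-yl)-1,3-dioxolan-2-one | CC(C)=CCC[C@@]1(C)OC(=O)O[C@H]1CC/C(C)=C/I | intermediate
25 | B-alkyl-9-borabicyclo[3.3.1]nonane from hydroboration of the vinyl group of 13 (configuration as in 13) | B1(CC[C@@]2(C)CCCC3=C2CC[C@H](C)[C@@]3(C)Cc2cc(OC)ccc2OC)C2CCCC1CCC2 | intermediate
26 | (4R,5S)-5-[(3E)-6-{(1R,5R,6S)-5-[(2,5-dimethoxyphenyl)methyl]-1,5,6-trimethyl-1,2,3,4,5,6,7,8-octahydronaphthalen-1-yl}-3-methylhex-3-en-1-yl]-4-methyl-4-(4-methylpent-3-en-1-yl)-1,3-dioxolan-2-one | CC(C)=CCC[C@@]1(C)OC(=O)O[C@H]1CC/C(C)=C/CC[C@@]1(C)CCCC2=C1CC[C@H](C)[C@@]2(C)Cc1cc(OC)ccc1OC | intermediate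
27 | 2-substituted 1,4-benzoquinone corresponding to 26 (configuration as in 26) | CC(C)=CCC[C@@]1(C)OC(=O)O[C@H]1CC/C(C)=C/CC[C@@]1(C)CCCC2=C1CC[C@H](C)[C@@]2(C)CC1=CC(=O)C=CC1=O | intermediate
28 | hydroquinone carbonate, the 2,5-dihydroxybenzyl analogue of 26 | CC(C)=CCC[C@@]1(C)OC(=O)O[C@H]1CC/C(C)=C/CC[C@@]1(C)CCCC2=C1CC[C@H](C)[C@@]2(C)Cc1cc(O)ccc1O | intermediate
29 | bis(hydrogen sulfate) of 28, cyclic carbonate intact | CC(C)=CCC[C@@]1(C)OC(=O)O[C@H]1CC/C(C)=C/CC[C@@]1(C)CCCC2=C1CC[C@H](C)[C@@]2(C)Cc1cc(OS(=O)(=O)O)ccc1OS(=O)(=O)O | intermediate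
30 | disodium salt of the target | CC(C)=CCC[C@@](C)(O)[C@@H](O)CC/C(C)=C/CC[C@@]1(C)CCCC2=C1CC[C@H](C)[C@@]2(C)Cc1cc(OS(=O)(=O)[O-])ccc1OS(=O)(=O)[O-].[Na+].[Na+] | intermediate
31 | CNP0442769.2, 2-{[(1R,2S,5R)-5-[(3E,7S,8R)-7,8-dihydroxy-4,8,12-trimethyltrideca-3,11-dien-1-yl]-1,2,5-trimethyl-1,2,3,4,5,6,7,8-octahydronaphthalen-1-yl]methyl}-1,4-phenylene bis(hydrogen sulfate) | CC(C)=CCC[C@@](C)(O)[C@@H](O)CC/C(C)=C/CC[C@@]1(C)CCCC2=C1CC[C@H](C)[C@@]2(C)Cc1cc(OS(=O)(=O)O)ccc1OS(=O)(=O)O | target

**Step count and risks**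

Total step count: 17. Longest linear sequence: 11 steps (steps 1–7 and 14–17); the side-chain branch is 6 steps (steps 8–13).

Three steps most likely to fail:

Step 5. The dienophile may add in the reversed orientation (C4 bonding to C2 instead of C5), or the diene may be consumed by acid-induced oligomerisation faster than it cycloadds. The fallback enforces the orientation with a donor on C1 and sets out from enol triflate 8. Stille coupling of 8 with tributyl(1-ethoxyvinyl)stannane (Pd(PPh3)4, LiCl) would give the ethoxydiene F1, which aqueous HCl work-up hydrolyses to the methyl enone F2. Treatment with i-Pr3SiOTf/Et3N would give the 2-silyloxydiene F3, a more reactive diene whose silyloxy group directs C4 to C5. Cycloaddition with 10 under the catalyst of step 5 would give the silyl enol ether aldehyde F4, and Wittig methylenation as in step 6 the vinyl compound F5. CsF/PhNTf2 would convert the silyl enol ether regiospecifically into the enol triflate F6, and reduction with Pd(OAc)2/PPh3/HCO2H/Bu3N would give 12, where the route is rejoined.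

Step 7. The C10 cation may be captured by the electron-rich dimethoxyarene (Friedel–Crafts ring closure onto C10) instead of losing H-5. The fallback takes the nucleophilic arene out of play first and sets out from 12. Oxidation with (NH4)2Ce(NO3)6 would give the quinone F7, and the same acid treatment would move the double bond to give the quinone F8. Reduction with Na2S2O4 would give the hydroquinone F9, and methylation with Me2SO4/K2CO3 in acetone would return 13.

Step 14. Transmetalation of the alkylborane may be slow, with protodeboronation competing, and the aqueous base may open the cyclic carbonate. The fallback is a base-free zinc coupling and sets out from 13. Its hydroboration product 25 would be treated with I2/NaOMe to give the primary iodide F10. Halogen–lithium exchange with t-BuLi (Et2O, −78 °C) would give the alkyllithium F11, and ZnCl2 the alkylzinc chloride F12. Negishi coupling of F12 with 24 under Pd(PPh3)4 in THF would give 26.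

**Further compounds**

F1 | step 5 | 2-{[(1R,6S)-2-(1-ethoxyethenyl)-1,6-dimethylcyclohex-2-en-1-yl]methyl}-1,4-dimethoxybenzene | CCOC(=C)C1=CCC[C@H](C)[C@@]1(C)Cc1cc(OC)ccc1OC
F2 | step 5 | 1-[(5S,6R)-6-[(2,5-dimethoxyphenyl)methyl]-5,6-dimethylcyclohex-1-en-1-yl]ethan-1-one | CC(=O)C1=CCC[C@H](C)[C@@]1(C)Cc1cc(OC)ccc1OC
F3 | step 5 | triisopropylsilyl dienol ether of F2 (2-silyloxydiene) | C=C(O[Si](C(C)C)(C(C)C)C(C)C)C1=CCC[C@H](C)[C@@]1(C)Cc1cc(OC)ccc1OC
F4 | step 5 | analogue of 11 carrying a triisopropylsilyloxy group on C1 of the core (silyl enol ether, C5 epimers) | O=C[C@@]1(C)CCC(O[Si](C(C)C)(C(C)C)C(C)C)=C2C1CC[C@H](C)[C@@]2(C)Cc1cc(OC)ccc1OC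
F5 | step 5 | analogue of 12 carrying a triisopropylsilyloxy group on C1 of the core | C=C[C@@]1(C)CCC(O[Si](C(C)C)(C(C)C)C(C)C)=C2C1CC[C@H](C)[C@@]2(C)Cc1cc(OC)ccc1OC
F6 | step 5 | analogue of 12 carrying a trifluoromethanesulfonyloxy group on C1 of the core (enol triflate) | C=C[C@@]1(C)CCC(OS(=O)(=O)C(F)(F)F)=C2C1CC[C@H](C)[C@@]2(C)Cc1cc(OC)ccc1OC
F7 | step 7 | 1,4-benzoquinone corresponding to 12 (C1=C10 alkene, C5 epimers) | C=C[C@@]1(C)CCC=C2C1CC[C@H](C)[C@@]2(C)CC1=CC(=O)C=CC1=O
F8 | step 7 | 1,4-benzoquinone corresponding to 13 (C5=C10 alkene) | C=C[C@@]1(C)CCCC2=C1CC[C@H](C)[C@@]2(C)CC1=CC(=O)C=CC1=O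
F9 | step 7 | hydroquinone corresponding to 13 | C=C[C@@]1(C)CCCC2=C1CC[C@H](C)[C@@]2(C)Cc1cc(O)ccc1O
F10 | step 14 | primary iodide, the 2-iodoethyl analogue of 13 at C4 | ICC[C@@]1(C)CCCC2=C1CC[C@H](C)[C@@]2(C)Cc1cc(OC)ccc1OC
F11 | step 14 | alkyllithium from F10 | [Li]CC[C@@]1(C)CCCC2=C1CC[C@H](C)[C@@]2(C)Cc1cc(OC)ccc1OC
F12 | step 14 | alkylzinc chloride from F11 | Cl[Zn]CC[C@@]1(C)CCCC2=C1CC[C@H](C)[C@@]2(C)Cc1cc(OC)ccc1OC
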